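# Proposed synthesis of (2R)-2,6-dihydroxy-2-[(2E,6E)-farnesyl]-1-benzofuran-3(2H)-one (10)

## Analysis of the target

- Compound 10 has a resorcinol-type benzene ring (C3a, C4–C7, C7a; free OH on C6, para to C3a). It is fused to the five-membered ring O1–C2–C3(=O)–C3a–C7a, and C2 carries an unbranched C15 chain (C1'–C12', alkenes at C2', C6', C10').
- The only stereocentre is C2. It is fully substituted and carries O1, a free OH, the carbonyl carbon C3 and C1'H2, so it is the cyclic hemiketal of an aryl alkyl 1,2-diketone.
- This makes C2 configurationally fragile. Loss of the o-acylphenoxide O1 from the C2 alkoxide opens the ring to an achiral diketone. In that open form C1'H2 is both allylic and α to a ketone, so base can also move C2'=C3' into conjugation or start a benzilic-type acyl shift.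
- The chain adds three trisubstituted alkenes that do not tolerate electrophilic oxidants or strong Brønsted and Lewis acids. Two of them (2'E, 6'E) have a geometry that is best bought and never touched.
- The C6 phenol is a vinylogous acid (para to C3=O) and needs masking whenever a base is present.
- The difficulty is therefore order and medium, not size. An oxygenated quaternary centre must be made enantioselectively beside a polyene, and the hemiketal OH must never exist as an alkoxide.
- Two features of the five-membered ring invite the key step. Enolisation across C2–C3 turns O1–C2–C3–C3a–C7a into the furan ring of an aromatic benzofuran, so a flat C2 nucleophile is unusually easy to reach. The array O=C3–C2–C1'–C2'=C3' is a γ,δ-unsaturated ketone, the retron of an allyl transfer to an enolate carbon.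

## Retrosynthetic reasoning

**10 ⇒ 9.** Only two O–Si bonds are cut. The hemiketal oxygen stays locked as a silyl ketal until the last operation, because a ketal cannot open to the achiral diketone. The cleavage takes place at silicon, so the C2–O bond and the configuration are untouched. The same reagent frees the C6 phenol, so both masks cost one step. The forward reaction has to run in a weakly acidic medium, so that the C2 oxygen is protonated as it is released.

**9 ⇒ 4 + 6 (through 7 and 8).** The C2–C1' bond is cut, the bond between the heterocycle and the whole C15 chain.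
- This cut leaves the bought 2'E,6'E chain intact.
- It puts the stereodefining event into a C–C bond formation on a carbon that already carries both oxygens.
- It divides the target into two halves of equal size.
- In the forward sense the racemic, acidic C2–H of 4 is removed. This erases that stereocentre in the planar aromatic anion 8, which is then dearomatised by attack on the chiral π-allyl complex 7 made from 6.
- One operation therefore joins the halves, builds the quaternary carbon and sets the only stereocentre.
- It must deliver C- rather than O-allylation, C2 rather than C3, the linear rather than the branched chain, and one face of 8.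

**4 ⇒ 2 (through 3).** The C2–O bond is cut. All oxidation chemistry is placed before the polyene enters, so chemoselectivity against three alkenes never arises. Oxygen transfer to the C2=C3 bond of the electron-rich benzofuran 2 gives 3. Its collapse moves the silyl group from O3 to O2, so the step installs the oxygen and its lock at once. The stereocentre formed here may be racemic, because the key step erases it.

**2 ⇒ 1 and 6 ⇒ 5.** Only O–Si and O–C(=O) bonds are cut. Double silylation of commercial 1 masks the phenol and aromatises the heterocycle in one step. Commercial 5 is activated at oxygen only, so neither the position nor the geometry of its alkenes is at risk.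

## Alternatives that were turned down

**Alternative 1:** (textbook) Disconnection of C2–OH. A 6-O-protected derivative of 1 is monoalkylated at C2 to give 2-farnesyl-6-silyloxybenzofuran-3(2H)-one A1. The forward key step is oxygen transfer from an enantiopure N-sulfonyloxaziridine to the enolate of A1. It was turned down for four reasons.
- The oxygen arrives on an anion, so the product is born as the C2 alkoxide. That alkoxide is the tetrahedral intermediate that expels O1 and gives the open diketone A2. Reclosure has no facial bias, so the selectivity leaks away in the flask, and A2 is exposed to base.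
- Neutral electrophilic oxygen donors avoid the alkoxide but cannot tell the C2=C3 enol ether from three trisubstituted alkenes.
- A1 is as acidic as its precursor and its anion is ambident. O-alkylation and double alkylation therefore burden the step that makes it.
- A stoichiometric chiral oxidant is spent, and no step is saved.

**Alternative 2:** Disconnection of C2–C1' together with C3–O by a sigmatropic shift with chirality transfer. A rhodium(II) carbene from the diazolactone A3 would take up the O–H of enantiopure (E)-nerolidol A4. Proton transfer would give the 2-hydroxybenzofuran allyl ether A5, and a [3,3] shift would give the free hemiketal A6 under neutral conditions. The idea is attractive but fails on structure.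
- C2'=C3' is created in the shift from a tertiary carbinol whose two substituents (CH3 and CH2CH2R) differ little in size, so E and Z chains must both form.
- The E and Z products arise from opposite faces of C2, so geometry and configuration are lost together.
- A geometry that can be bought is given away.
- The oxonium ylide of a donor/acceptor carbene and a tertiary allylic alcohol has a direct [2,3] path to the carbene carbon. This leads to the isomeric and more stable lactone A7.
- Enantiopure A4 costs several steps of its own.

**Alternative 3:** Biomimetic change of skeleton. The chain is placed on C3 of a 4,7-dihydroxycoumarin to give A8. Aerobic oxygenation at C3 gives the hydroperoxide A9. Lactone opening and decarboxylative fragmentation contract the ring by way of the open diketone A10. The route is very short, but it was turned down.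
- The carbon that becomes C2 passes through a planar ketone in A10, so any configuration set at A9 is erased.
- The final closure of O1 onto C2 is uncontrolled and gives the racemate of 10.
- A single enantiomer would then need a resolution on the labile hemiketal itself.
- The oxygenation runs under basic, radical-prone conditions in the presence of the polyene.

Key step: step 4

**Assumption 1:** hemiketal 10 is taken to hold its configuration at or below room temperature in neutral to weakly acidic, amine-poor media, where ring–chain exchange of hemiketals is slowest.

**Assumption 2:** the ligand enantiomer is taken to be the one that delivers the (2S) product 9. Both hands of the ligand are equally available.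

## Steps

Step 1
Reactants: 1 6-hydroxy-1-benzofuran-3(2H)-one
Product: 2 3,6-bis[(tert-butyldimethylsilyl)oxy]-1-benzofuran
Conditions: TBSOTf (2.3 equiv), Et3N (3 equiv), CH2Cl2, 0 °C to rt
Reagents that add atoms: tert-butyldimethylsilyl triflate (TBSOTf), CC(C)(C)[Si](C)(C)OS(=O)(=O)C(F)(F)F
Why: Soft enolisation and O-silylation; the gain of furan aromaticity drives silylation at O3 rather than at carbon, and the acidic C6 phenol is silylated in the same operation. No stereocentre is involved.

Step 2
Reactants: 2 3,6-bis[(tert-butyldimethylsilyl)oxy]-1-benzofuran
Product: 4 rac-2,6-bis[(tert-butyldimethylsilyl)oxy]-1-benzofuran-3(2H)-one, via siloxy epoxide 3 (not isolated)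
Conditions: dimethyldioxirane (1.0 equiv, acetone), CH2Cl2, −78 to 0 °C
Reagents that add atoms: dimethyldioxirane, CC1(C)OO1
Why: Rubottom oxidation under neutral conditions; the C2=C3 enol ether is the most electron-rich π bond, and epoxide 3 opens with O1/OSi assistance and 1,4-silyl transfer from O3 to O2. The C2 stereocentre forms as a racemate, which is harmless because step 4 erases it, and no alkene of the chain is yet present.

Step 3
Reactants: 5 (2E,6E)-farnesol
Product: 6 tert-butyl (2E,6E)-3,7,11-trimethyldodeca-2,6,10-trien-1-yl carbonate
Conditions: Boc2O (1.2 equiv), DMAP (10 mol %), CH2Cl2, 0 °C to rt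
Reagents that add atoms: di-tert-butyl dicarbonate (Boc2O), CC(C)(C)OC(=O)OC(=O)OC(C)(C)C
Why: DMAP-catalysed O-acylation of a primary alcohol; the allylic C–O bond is not broken, so alkene position and E,E geometry are kept.

Step 4
Reactants: 4 rac-2,6-bis[(tert-butyldimethylsilyl)oxy]-1-benzofuran-3(2H)-one; 6 tert-butyl (2E,6E)-farnesyl carbonate
Product: 9 (2S)-2,6-bis[(tert-butyldimethylsilyl)oxy]-2-[(2E,6E)-3,7,11-trimethyldodeca-2,6,10-trien-1-yl]-1-benzofuran-3(2H)-one, via π-farnesylpalladium cation 7 (not isolated), via benzofuran-3-olate 8 (not isolated)
Conditions: Pd2(dba)3·CHCl3 (2.5 mol %), trans-N,N'-bis[2-(diphenylphosphino)benzoyl]cyclohexane-1,2-diamine (7.5 mol %, enantiomer chosen for the (2S) product), toluene (degassed), 0 °C to rt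
Reagents that add atoms: none
Why: Pd(0) ionises 6 with decarboxylation to the cationic π-allyl complex 7 and tert-butoxide, which removes the acidic C2–H of 4 and so erases its racemic stereocentre in the planar, aromatic 2-siloxybenzofuran-3-olate 8. Outer-sphere attack of C2 of 8 on the unsubstituted terminus C1' of 7 forms the C2–C1' bond, dearomatises the furan ring and restores the C3 ketone; the type is the Tsuji–Trost asymmetric allylic alkylation of a prochiral stabilised enolate, with the linear prenylation and geranylation of 3-substituted oxindoles and the allylation of siloxy- and acyloxy-enediol derivatives as closest relatives. No ring is closed. The one new stereocentre, C2, is controlled by the chiral pocket of the C2-symmetric diamide bisphosphine, which in the tight ion pair favoured by toluene admits one face of 8, the bulky OTBS group on C2 and the flat benzo flank being the elements that are told apart. Four selectivities are needed: C over O (O3-allylation is reversible under Pd(0) because 8 is a good leaving group, C-allylation is not), C2 over C3 (the silyl group stays on O2 because the exocyclic C2–O and C3–O bonds of a five-membered ring splay apart and disfavour the cyclic pentacoordinate silicon of a 1,4-shift), linear over branched (attack at C3' would join two fully substituted carbons), and retention of the 2'E geometry (syn/anti exchange would need palladium σ-bound to the tertiary C3'). The isolated alkenes, both silyl ethers and the ketone are inert to Pd(0) in a medium that never holds more base than substrate.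

Step 5
Reactants: 9 (2S)-2,6-bis[(tert-butyldimethylsilyl)oxy]-2-[(2E,6E)-farnesyl]-1-benzofuran-3(2H)-one
Product: 10 (2R)-2,6-dihydroxy-2-[(2E,6E)-3,7,11-trimethyldodeca-2,6,10-trien-1-yl]-1-benzofuran-3(2H)-one
Conditions: HF·pyridine, excess pyridine, THF, 0 °C; quench into pH 6 phosphate buffer
Reagents that add atoms: none
Why: Fluoride-mediated desilylation at silicon; both oxygens are good leaving groups (vinylogous-acid phenoxide, α-keto hemiketal oxygen) and are protonated as they leave, so no alkoxide builds up and the C2–O bond is never broken. The configuration is retained; the descriptor changes from S to R only because OSi outranks O1 while OH does not.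

## Compound list

| No. | Name | SMILES | Role |
|---|---|---|---|
| 1 | 6-hydroxy-1-benzofuran-3(2H)-one | O=C1COc2cc(O)ccc21 | starting material |
| 2 | 3,6-bis[(tert-butyldimethylsilyl)oxy]-1-benzofuran | CC(C)(C)[Si](C)(C)Oc1ccc2c(O[Si](C)(C)C(C)(C)C)coc2c1 | intermediate |
| 3 | rac-2,3-epoxy-3,6-bis[(tert-butyldimethylsilyl)oxy]-2,3-dihydro-1-benzofuran | CC(C)(C)[Si](C)(C)Oc1ccc2c(c1)OC1OC21O[Si](C)(C)C(C)(C)C | intermediate |
| 4 | rac-2,6-bis[(tert-butyldimethylsilyl)oxy]-1-benzofuran-3(2H)-one | CC(C)(C)[Si](C)(C)Oc1ccc2C(=O)C(O[Si](C)(C)C(C)(C)C)Oc2c1 | intermediate |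
| 5 | (2E,6E)-farnesol | CC(C)=CCC/C(C)=C/CC/C(C)=C/CO | starting material |
| 6 | tert-butyl (2E,6E)-farnesyl carbonate | CC(C)=CCC/C(C)=C/CC/C(C)=C/COC(=O)OC(C)(C)C | intermediate |
| 7 | η3-(2E,6E)-farnesylpalladium cation (drawn σ-bound at C1', bisphosphine omitted) | CC(C)=CCC/C(C)=C/CC/C(C)=C/C[Pd+] | intermediate |
| 8 | 2,6-bis[(tert-butyldimethylsilyl)oxy]-1-benzofuran-3-olate | CC(C)(C)[Si](C)(C)Oc1ccc2c([O-])c(O[Si](C)(C)C(C)(C)C)oc2c1 | intermediate |
| 9 | (2S)-2,6-bis[(tert-butyldimethylsilyl)oxy]-2-[(2E,6E)-farnesyl]-1-benzofuran-3(2H)-one | CC(C)=CCC/C(C)=C/CC/C(C)=C/C[C@@]1(O[Si](C)(C)C(C)(C)C)Oc2cc(O[Si](C)(C)C(C)(C)C)ccc2C1=O | intermediate |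
| 10 | (2R)-2,6-dihydroxy-2-[(2E,6E)-farnesyl]-1-benzofuran-3(2H)-one | CC(C)=CCC/C(C)=C/CC/C(C)=C/C[C@@]1(O)Oc2cc(O)ccc2C1=O | target |

## Step count and least certain steps

Total step count: 5. Longest linear sequence: 4 steps (1 → 2 → 4 → 9 → 10).

**Step 4 (key step).**
- *What may go wrong.* The most likely failure is insufficient facial discrimination of the flat anion, because both flanks of C2 are oxygen-substituted and the electrophile terminus is remote from the ligand walls. There are two secondary risks. If C–C bond formation is slow, the π-allyl complex may be lost by β-hydride elimination. If the silyl group migrates from O2 to O3 in the anion, the site of allylation would shift.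
- *Fallback.* It sets out from 4 and returns at 9, and it replaces catalytic enantioselection by separation of locked enantiomers. Compound 4 is C-alkylated with (2E,6E)-farnesyl bromide (K2CO3, acetone, rt). The SN2 reaction at the primary allylic carbon keeps the chain linear and E,E. The product is the racemic silyl ketal rac-2,6-bis[(tert-butyldimethylsilyl)oxy]-2-[(2E,6E)-farnesyl]-1-benzofuran-3(2H)-one F1. C2 is a ketal, so the enantiomers cannot interconvert and are separated by preparative SFC on a polysaccharide phase. The (2S) enantiomer is 9, and the (2R)-enantiomer of the silyl ketal F2 is set aside.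

**Step 5.**
- *What may go wrong.* The most likely failure is erosion of configurational purity by ring–chain exchange of the freshly released hemiketal, catalysed by fluoride or pyridine acting as general bases. Slow cleavage of the hindered O2 silyl group would prolong the exposure.
- *Fallback.* It sets out from 9 and returns at 10, and it stages the end-game and releases the hemiketal hydrolytically. The activated aryl silyl ether is removed first, while C2 is still locked (LiOAc cat., moist DMF, rt). This gives (2S)-2-[(tert-butyldimethylsilyl)oxy]-2-[(2E,6E)-farnesyl]-6-hydroxy-1-benzofuran-3(2H)-one F3. Only then is the O2–Si bond hydrolysed under acid catalysis (AcOH/THF/H2O, rt), without fluoride or amine, at the acidity where hemiketal opening is slowest.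

**Step 2.**
- *What may go wrong.* The most likely failures are capture of the opened epoxide by adventitious water before the silyl group has migrated, and further oxidation of the still enolisable product.
- *Fallback.* It sets out from 2 and returns at 4, and it replaces oxygen transfer by halogenation and substitution. NBS (THF, −78 °C) converts 2 into rac-2-bromo-6-[(tert-butyldimethylsilyl)oxy]-1-benzofuran-3(2H)-one F4. Silver-assisted hydrolysis of Koenigs–Knorr type (Ag2CO3, aqueous acetone) gives the hemiacetal rac-2-hydroxy-6-[(tert-butyldimethylsilyl)oxy]-1-benzofuran-3(2H)-one F5. Silylation (TBSCl, imidazole, DMF) then gives 4.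

## Further compounds

F1 | step 4 | rac-2,6-bis[(tert-butyldimethylsilyl)oxy]-2-[(2E,6E)-farnesyl]-1-benzofuran-3(2H)-one | CC(C)=CCC/C(C)=C/CC/C(C)=C/CC1(O[Si](C)(C)C(C)(C)C)Oc2cc(O[Si](C)(C)C(C)(C)C)ccc2C1=O
F2 | step 4 | (2R)-2,6-bis[(tert-butyldimethylsilyl)oxy]-2-[(2E,6E)-farnesyl]-1-benzofuran-3(2H)-one | CC(C)=CCC/C(C)=C/CC/C(C)=C/C[C@]1(O[Si](C)(C)C(C)(C)C)Oc2cc(O[Si](C)(C)C(C)(C)C)ccc2C1=O
F3 | step 5 | (2S)-2-[(tert-butyldimethylsilyl)oxy]-2-[(2E,6E)-farnesyl]-6-hydroxy-1-benzofuran-3(2H)-one | CC(C)=CCC/C(C)=C/CC/C(C)=C/C[C@@]1(O[Si](C)(C)C(C)(C)C)Oc2cc(O)ccc2C1=O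
F4 | step 2 | rac-2-bromo-6-[(tert-butyldimethylsilyl)oxy]-1-benzofuran-3(2H)-one | CC(C)(C)[Si](C)(C)Oc1ccc2C(=O)C(Br)Oc2c1
F5 | step 2 | rac-2-hydroxy-6-[(tert-butyldimethylsilyl)oxy]-1-benzofuran-3(2H)-one | CC(C)(C)[Si](C)(C)Oc1ccc2C(=O)C(O)Oc2c1
A1 | alternative 1 | rac-6-[(tert-butyldimethylsilyl)oxy]-2-[(2E,6E)-farnesyl]-1-benzofuran-3(2H)-one | CC(C)=CCC/C(C)=C/CC/C(C)=C/CC1Oc2cc(O[Si](C)(C)C(C)(C)C)ccc2C1=O
A2 | alternative 1 | (4E,8E)-1-{4-[(tert-butyldimethylsilyl)oxy]-2-hydroxyphenyl}-5,9,13-trimethyltetradeca-4,8,12-triene-1,2-dione | CC(C)=CCC/C(C)=C/CC/C(C)=C/CC(=O)C(=O)c1ccc(O[Si](C)(C)C(C)(C)C)cc1O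
A3 | alternative 2 | 6-[(tert-butyldimethylsilyl)oxy]-3-diazo-1-benzofuran-2(3H)-one | [N-]=[N+]=C1C(=O)Oc2cc(O[Si](C)(C)C(C)(C)C)ccc21
A4 | alternative 2 | (3S,6E)-nerolidol | C=C[C@@](C)(O)CC/C=C(\C)CCC=C(C)C
A5 | alternative 2 | 6-[(tert-butyldimethylsilyl)oxy]-3-{[(3S,6E)-3,7,11-trimethyldodeca-1,6,10-trien-3-yl]oxy}-1-benzofuran-2-ol | C=C[C@](C)(CC/C=C(\C)CCC=C(C)C)Oc1c(O)oc2cc(O[Si](C)(C)C(C)(C)C)ccc12
A6 | alternative 2 | (2R)-6-[(tert-butyldimethylsilyl)oxy]-2-[(2E,6E)-farnesyl]-2-hydroxy-1-benzofuran-3(2H)-one | CC(C)=CCC/C(C)=C/CC/C(C)=C/C[C@@]1(O)Oc2cc(O[Si](C)(C)C(C)(C)C)ccc2C1=O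
A7 | alternative 2 | 6-[(tert-butyldimethylsilyl)oxy]-3-[(2E,6E)-farnesyl]-3-hydroxy-1-benzofuran-2(3H)-one | CC(C)=CCC/C(C)=C/CC/C(C)=C/CC1(O)C(=O)Oc2cc(O[Si](C)(C)C(C)(C)C)ccc21
A8 | alternative 3 | 3-[(2E,6E)-farnesyl]-4,7-dihydroxy-2H-chromen-2-one | CC(C)=CCC/C(C)=C/CC/C(C)=C/CC1=C(O)c2ccc(O)cc2OC1=O
A9 | alternative 3 | 3-[(2E,6E)-farnesyl]-3-hydroperoxy-7-hydroxychromane-2,4-dione | CC(C)=CCC/C(C)=C/CC/C(C)=C/CC1(OO)C(=O)Oc2cc(O)ccc2C1=O
A10 | alternative 3 | (4E,8E)-1-(2,4-dihydroxyphenyl)-5,9,13-trimethyltetradeca-4,8,12-triene-1,2-dione | CC(C)=CCC/C(C)=C/CC/C(C)=C/CC(=O)C(=O)c1ccc(O)cc1O
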